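# Proposed total synthesis of CNP0241834.3 by dienamine bicyclisation of an acyclic trialdehyde

**Conventions.** Ring atoms carry iridoid numbers: C1 acetal carbon, O2, C3=C4 enol ether, C5 and C9 ring fusion, C6, C7, C8, C10 on C8, C11 on C4. β is the face of H5 and H9. Ring A is the dihydropyran, ring B the cyclopentane. Compound numbers follow the order of first appearance in the steps.

**Remark on the chemistry (assumption).** The sense of asymmetric induction in step 6 is assigned from the usual steric model of diarylprolinol silyl ether enamines and dienamines: bond formation on the face of the s-trans (E)-enamine that is remote from the CPh2OSiMe3 group. On that model the (R)-catalyst is required.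

## Analysis of the target

The target is a cyclopenta[c]pyran: ring A (C1, O2, C3=C4, C5, C9), a dihydropyran, is cis-fused along C5–C9 to ring B, the cyclopentane C5–C9. C1 is an acetal carbon esterified with (S)-3-methylpentanoic acid, C4 bears the hydroxymethyl carbon C11, C7 a secondary hydroxyl, and C8 a tertiary hydroxyl together with C10, which is esterified with (E)-p-coumaric acid. The five ring stereocentres are (1R,4aR,6R,7S,7aR) in cyclopenta[c]pyran numbering; the C1 acyloxy group, the 7-hydroxyl and C10 lie on the β face with H5 and H9, the 8-hydroxyl is α, so the 7,8-diol is trans, and a sixth stereocentre sits in the acyl chain. Sensitive groups are the C1 acyl acetal (acid, base, nucleophiles), the electron-rich enol ether with its allylic 11-hydroxyl (acid), two different esters that no reduction may touch, and the cinnamate alkene and phenol (oxidants). The difficulty lies in the tertiary carbinol C8, whose hydroxyl sits on the concave face of ring B between C7 and C9, in telling four hydroxyls apart, and in setting the absolute configuration without a ring from the chiral pool. The plan exploits a hidden 1,5-dicarbonyl relationship: C1 and C3 are both at the aldehyde oxidation level and are linked through C9, C5 and C4, and C11, the second carbon on C4, can be raised to that level as well. Opening ring A at O2–C1 and ring B at C5–C9 therefore leads to an acyclic, achiral ten-carbon trialdehyde, 8, whose C8=C10 alkene stands for the later 8,10-diol and activates C7 for oxidation.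

## Retrosynthetic reasoning

**C11–H (23 from 22).** The hydroxymethyl group is traced back to the C11 aldehyde of 22. As long as C11 is a formyl group, the C3=C4 enol ether is a vinylogous formate, inert to electrophilic oxidants and tolerant of acid, and C1 behaves like an acylal. The forward step must reduce one conjugated aldehyde in the presence of two esters, and the acid-labile 4-hydroxymethyl enol ether then appears only at the very end.

**O–Si and O10–acyl (22 from 21, 21 from 17 and 20).** Both silyl ethers of 21 are removed together. The ester bond at O10 is cut to diol 17 and acid 20, which comes from p-coumaric acid 18 by silylation of the phenol. The phenol and O7 carry the same silyl group so that one operation frees both. The forward esterification only has to tell a primary from a tertiary hydroxyl.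

**C8–O, C10–O and C7–O (17 from 16, 16 from 15, 15 from 14).** The 8,10-diol is cut back to the 1,1-disubstituted alkene of 16, and the C7 oxygen to the allylic C–H of 14. One alkene thus encodes three oxygens. The order matters: O7 must be in place, and silylated, before the dihydroxylation so that it can steer the reagent to the α face of C8. The dihydroxylation must precede the arrival of the cinnamate alkene.

**C1–O acyl (14 from 11 and 13).** The ester at C1 is cut to lactol 11 and anhydride 13, which is made from two molecules of acid 12. Putting the final acyl group on at once locks the lactol against ring opening and spends no protecting group on C1.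

**C5–C9 and O2–C1 (11 from 8).** Both rings are opened at the two bonds that the 1,5-dicarbonyl relationship offers. This leads to trialdehyde 8, which has no stereocentre and no ring. No other pair of cuts removes both rings and three stereocentres at once while leaving C1, C3 and C11 at the oxidation level they need. The forward reaction has to make C9 nucleophilic through a chiral secondary amine, join it to C5, close O2 onto C1, and leave the C8=C10 alkene unconjugated.

**C4=C5, oxidation level, C6–C7 of the terpene (8 from 7, 7 from 6, 6 from 4 and 5, 4 from 2, 2 from 1).** The three formyl groups come from triol 7 by oxidation, and 7 from malonate 6 by hydride reduction. The C4=C5 alkene is cut to aldehyde 4 and dimethyl malonate 5. Aldehyde 4 comes from geranyl acetate 1 by cleavage of the remote alkene through epoxide 2. This supplies C1 and C5–C10 with the (E)-alkene already in place.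

## Alternatives that were turned down

**Alternative 1: late oxygen insertion into a carbocycle.**
- Disconnection: O2 is taken out of ring A, which gives A1, a cis-bicyclo[3.3.0]octan-3-one in which C1, already carrying its silyloxy group, is bonded directly to the C3 carbonyl carbon.
- Forward key step: a Baeyer–Villiger ring expansion. The Criegee adduct at the C3 carbonyl rearranges by shift of C1, the better migrating group because of its oxygen substituent, with its configuration kept. O2 is thereby inserted between C1 and C3 and the lactone acetal A2 results.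
- For: every ring stereocentre can be set on a rigid carbocycle by convex-face chemistry before the sensitive heterocycle exists. The 7,8,10-triol arrives already differentiated by a silylene. The key reaction is a well-known type with a predictable migrating group.
- Against: in A2, C3 is a lactone carbonyl and C4 an sp3 centre. The enol ether must then be made by reducing and dehydrating a lactone that is itself an acyl acetal. The C1 silyl ether must later be exchanged for the acyl group through a free lactol. A1, with six stereocentres, needs a long linear build-up.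
- Comparison: Alternative 1 is stronger on the security of C7 and C8, which never depend on a late face preference. The chosen route offers both rings, three stereocentres and the correct oxidation level at C1, C3 and C11 in one operation from a five-step achiral precursor, with no redox work at C3.

**Alternative 2: nickel-catalysed reductive ynal cyclisation closing C7–C8.**
- Disconnection: the C7–C8 bond of ring B, giving A3, a dihydropyran with an ethynyl group on C9 and a 2-oxoethyl group on C5.
- Forward key step: a zerovalent nickel catalyst made from Ni(cod)2 and PBu3 joins the aldehyde carbon C7 to the inner alkyne carbon C8 by oxidative cyclisation, and Et3SiH cleaves the nickelacycle. The result is A4, with the 7-silyloxy group and the 8(10)-methylene in place.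
- For: the reaction type is established. It delivers in the ring-forming step the 7-oxygen and the exocyclic alkene that the chosen route makes by a separate allylic oxidation. On this point Alternative 2 is stronger, since no choice between C7–H and C9–H arises.
- Against: the difficulty moves into A3, whose three contiguous stereocentres (C1, C9, C5) on ring A need their own asymmetric construction. The C7 configuration depends on how the side chain folds at nickel. C11 is an ester and needs a strong hydride before either acyl group can be present, so C1 and C11 both need protecting-group exchanges. The face question of the later dihydroxylation remains.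
- Comparison: the chosen route is shorter and keeps C11 as an aldehyde that a mild hydride can reduce last.

**Alternative 3: silicon-tethered delivery of C10 from O7.**
- Disconnection: the C8–C10 bond, giving A5, a 10-nor C8 ketone whose 7β-oxygen carries an (iodomethyl)dimethylsilyl group.
- Forward key step: t-BuLi turns the C–I bond of A5 into a C–Li bond, and the silylmethyl carbanion, held on the β face by its tether to O7, attacks the neighbouring ketone. The five-membered silicon ring of A6 can only form cis, which places C10 β and the new hydroxyl α. Oxidative C–Si cleavage would then free O7 and O10.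
- For: the configuration of the tertiary carbinol is dictated by the tether and not by a face preference. This is stronger than the chosen route at its weakest stereochemical point.
- Against: A5 is a ketone whose α-carbon C9 bears the acetal carbon, so it is open to epimerisation and β-elimination of O2 under strongly basic conditions. t-BuLi excludes esters and aldehydes, so C1 and C11 travel as silyl ethers and four hydroxyls must be told apart afterwards. The skeleton is built one carbon short. A5 itself presupposes a full synthesis of the bicycle.
- Comparison: the chosen route carries all ten skeletal carbons from the start and uses no protecting group on C1, C10 or C11. Its C8 question is backed by a directed-epoxidation fallback.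

Key step: step 6

## Steps

Step 1
Reactants: 1 geranyl acetate
Product: 2 (2E)-5-(3,3-dimethyloxiran-2-yl)-3-methylpent-2-en-1-yl acetate (racemic at the epoxide carbon)
Conditions: mCPBA (1.05 equiv), NaHCO3, CH2Cl2, 0 °C
Reagents that add atoms: meta-chloroperbenzoic acid, OOC(=O)c1cccc(Cl)c1
Why: Prilezhaev epoxidation is electrophilic and should pick the remote, more electron-rich 6,7-alkene over the 2,3-alkene, which is deactivated by the allylic acetate; the new stereocentre is racemic and is removed in step 2.

Step 2
Reactants: 2 (2E)-5-(3,3-dimethyloxiran-2-yl)-3-methylpent-2-en-1-yl acetate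
Product: 4 (2E)-3-methyl-6-oxohex-2-en-1-yl acetate, via glycol 3 (not isolated)
Conditions: H5IO6 (1.1 equiv), THF/H2O, 0 °C to rt
Reagents that add atoms: none
Why: Periodic acid opens the epoxide with water at its tertiary carbon to glycol 3 and cleaves it in the same flask (glycol cleavage), so the water oxygen leaves with the acetone and the epoxide oxygen ends as the aldehyde oxygen of 4; the allylic acetate and the (E)-alkene are inert.

Step 3
Reactants: 4 (2E)-3-methyl-6-oxohex-2-en-1-yl acetate; 5 dimethyl malonate
Product: 6 dimethyl 2-[(4E)-6-acetoxy-4-methylhex-4-en-1-ylidene]malonate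
Conditions: piperidine (0.1 equiv), AcOH (0.1 equiv), 4 Å MS, toluene, rt to 40 °C
Reagents that add atoms: none
Why: Knoevenagel condensation under piperidinium acetate catalysis with removal of water; the malonate is symmetric, so the new C4=C5 alkene has no geometry to control.

Step 4
Reactants: 6 dimethyl 2-[(4E)-6-acetoxy-4-methylhex-4-en-1-ylidene]malonate
Product: 7 2-[(4E)-6-hydroxy-4-methylhex-4-en-1-ylidene]propane-1,3-diol
Conditions: DIBAL-H (8 equiv), CH2Cl2, −78 to 0 °C; aq. potassium sodium tartrate work-up
Reagents that add atoms: none
Why: Excess DIBAL-H should reduce the two conjugated esters in the 1,2 sense to the 2-alkylidene-1,3-diol and cleave the acetate reductively, bringing C1, C3 and C11 to the allylic alcohol level in one step.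

Step 5
Reactants: 7 2-[(4E)-6-hydroxy-4-methylhex-4-en-1-ylidene]propane-1,3-diol
Product: 8 (6E)-2-formyl-6-methylocta-2,6-dienedial
Conditions: activated MnO2 (30 equiv), CH2Cl2, rt; filtration through Celite under argon, used crude at once
Reagents that add atoms: none
Why: All three hydroxyls are allylic, so MnO2 should oxidise them to aldehydes under neutral heterogeneous conditions without isomerising the alkenes; 8 is an electron-poor alkylidene malondialdehyde and is therefore not stored or chromatographed.

Step 6
Reactants: 8 (6E)-2-formyl-6-methylocta-2,6-dienedial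
Product: 11 (1S,4aR,7aR)-1-hydroxy-7-methylidene-1,4a,5,6,7,7a-hexahydrocyclopenta[c]pyran-4-carbaldehyde (8(10)-methylene-11-oxo iridoid lactol), via dienamine 9 (not isolated), via cyclic aminal 10 (not isolated)
Conditions: (R)-2-[diphenyl(trimethylsilyloxy)methyl]pyrrolidine (20 mol%), PhCO2H (20 mol%), H2O (2 equiv), toluene (0.05 M), 0 °C to rt; crude lactol taken directly into step 8
Reagents that add atoms: none
Why: Proposed new method: the catalyst forms an iminium ion at the C1 aldehyde of 8 (the only enal without an α-substituent), removal of a γ-proton from the C10 methyl group gives the (E)-dienamine 9 with the C8=C10 alkene now terminal, C9 of 9 attacks C5 of the doubly formyl-activated alkene in a Michael addition, and the resulting malondialdehyde enolate closes through oxygen onto the C1 iminium carbon to give aminal 10, which the water freed in the condensation converts into 11 and free catalyst; the nearest known reaction types are the dienamine-mediated intramolecular Rauhut–Currier-type Michael cyclisation of dienedials and the amine-catalysed inverse-electron-demand oxa-Diels–Alder reaction of enamines with unsaturated carbonyl compounds, which have not yet been combined on one chain. Ring B closes 5-exo-trig at the acceptor with the enamine double bond exocyclic to the new ring, and ring A closes 6-exo-trig by attack of the enolate oxygen on the iminium carbon, so that overall the C1=C9 enamine adds across the O=C3–C4=C5 oxadiene in a formal intramolecular [4+2] sense. C9 is controlled by the catalyst: its CPh2OSiMe3 group blocks one face of the s-trans (E)-dienamine, and with the (R)-catalyst C5 should bond to the Re face of C9 and give 9R. C5 is controlled by the C6–C7–C8 tether, which can bridge C5 and C9 in the bicyclic transition state only if H5 and H9 are cis, and a trans Michael adduct, unable to close ring A, can revert. C1 is under thermodynamic control, the lactol being expected to rest as the β-anomer with an axial hydroxyl on the convex face (anomeric effect). The step needs C9 rather than C10 to react and the C10-derived rather than the C7-derived dienamine to cyclise: only bond formation at C9 brings the iminium carbon within reach of the enolate oxygen, and the C7-derived dienamine could close only to a ring with an endocyclic double bond, so ring closure to 10 should pull the equilibrating intermediates through a single channel. Because both acceptor carbonyls are formyl groups its alkene has no geometry, and because C1 ends as an acetal carbon the C8=C10 alkene cannot move into conjugation.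

Step 7
Reactants: 12 (3S)-3-methylpentanoic acid (two molecules per molecule of product)
Product: 13 (3S)-3-methylpentanoic anhydride
Conditions: 12 (2.0 equiv), DCC (1.0 equiv), CH2Cl2, 0 °C to rt; filtration of the urea
Reagents that add atoms: (3S)-3-methylpentanoic acid (the second molecule of 12), CC[C@H](C)CC(=O)O
Why: Carbodiimide dehydration: one molecule of 12 is activated as its O-acylisourea and acylated by the carboxylate of a second molecule, so two molecules of acid give one of the symmetrical anhydride and the water is taken up by DCC; the β-stereocentre is not enolisable and stays untouched.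

Step 8
Reactants: 11 (1S,4aR,7aR)-1-hydroxy-7-methylidene-1,4a,5,6,7,7a-hexahydrocyclopenta[c]pyran-4-carbaldehyde; 13 (3S)-3-methylpentanoic anhydride
Product: 14 (1R,4aR,7aR)-4-formyl-7-methylidene-1,4a,5,6,7,7a-hexahydrocyclopenta[c]pyran-1-yl (3S)-3-methylpentanoate
Conditions: 13 (1.5 equiv), Et3N (2 equiv), DMAP (0.1 equiv), CH2Cl2, −20 to 0 °C
Reagents that add atoms: none
Why: DMAP-catalysed O-acylation of the lactol hydroxyl; the equilibrating lactol should be acylated as the β-anomer (acyloxy group axial, on the convex face, trans to C8), which fixes C1, and the low temperature and weak base should keep C9 from epimerising.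

Step 9
Reactants: 14 (1R,4aR,7aR)-4-formyl-7-methylidene-1,4a,5,6,7,7a-hexahydrocyclopenta[c]pyran-1-yl (3S)-3-methylpentanoate
Product: 15 (1R,4aR,6R,7aR)-4-formyl-6-hydroxy-7-methylidene-1,4a,5,6,7,7a-hexahydrocyclopenta[c]pyran-1-yl (3S)-3-methylpentanoate (7β-alcohol in iridoid numbering)
Conditions: SeO2 (0.3 equiv), t-BuOOH (3 equiv), CH2Cl2, 0 °C to rt
Reagents that add atoms: tert-butyl hydroperoxide, CC(C)(C)OO (the oxygen is relayed through SeO2, O=[Se]=O)
Why: SeO2 allylic hydroxylation (ene reaction, then [2,3]-sigmatropic shift) of a 1,1-disubstituted alkene should occur at the allylic CH2 (C7) in preference to the allylic CH (C9), with the alkene returning to C8=C10; oxygen should be delivered to C7 on the convex β face, and the push-pull C3=C4 alkene is too electron-poor to react.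

Step 10
Reactants: 15 (1R,4aR,6R,7aR)-4-formyl-6-hydroxy-7-methylidene-1,4a,5,6,7,7a-hexahydrocyclopenta[c]pyran-1-yl (3S)-3-methylpentanoate
Product: 16 (1R,4aR,6R,7aR)-6-[(tert-butyldimethylsilyl)oxy]-4-formyl-7-methylidene-1,4a,5,6,7,7a-hexahydrocyclopenta[c]pyran-1-yl (3S)-3-methylpentanoate
Conditions: TBSOTf (1.3 equiv), 2,6-lutidine (2.5 equiv), CH2Cl2, −78 °C
Reagents that add atoms: tert-butyldimethylsilyl trifluoromethanesulfonate, CC(C)(C)[Si](C)(C)OS(=O)(=O)C(F)(F)F
Why: Silylation of the secondary allylic alcohol with a silyl triflate and a hindered, non-nucleophilic base that should spare the C1 ester; the bulky ether is needed to steer step 11.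

Step 11
Reactants: 16 (1R,4aR,6R,7aR)-6-[(tert-butyldimethylsilyl)oxy]-4-formyl-7-methylidene-1,4a,5,6,7,7a-hexahydrocyclopenta[c]pyran-1-yl (3S)-3-methylpentanoate
Product: 17 (1R,4aR,6R,7S,7aR)-6-[(tert-butyldimethylsilyl)oxy]-4-formyl-7-hydroxy-7-(hydroxymethyl)-1,4a,5,6,7,7a-hexahydrocyclopenta[c]pyran-1-yl (3S)-3-methylpentanoate
Conditions: OsO4 (5 mol%), NMO (1.5 equiv), acetone/H2O (8:1), 0 °C; Na2SO3 quench
Reagents that add atoms: N-methylmorpholine N-oxide, C[N+]1([O-])CCOCC1; water, O (both oxygens are relayed through OsO4, O=[Os](=O)(=O)=O)
Why: Catalytic OsO4 cis-dihydroxylation of the only electron-rich alkene left; by the empirical anti rule for osmylation of allylic ethers, reinforced by the bulk of the β-silyloxy group on the otherwise more open convex face, the reagent should add to the α face of C8=C10 and set C8 with 8-OH α and C10 β. The C3=C4 alkene is deactivated by the C11 formyl group.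

Step 12
Reactants: 18 p-coumaric acid
Product: 20 (2E)-3-[4-(tert-butyldimethylsilyloxy)phenyl]prop-2-enoic acid, via bis-silyl compound 19 (not isolated)
Conditions: TBSCl (2.4 equiv), imidazole (5 equiv), DMF, rt; then AcOH/THF/H2O, rt
Reagents that add atoms: tert-butyldimethylsilyl chloride, CC(C)(C)[Si](C)(C)Cl
Why: Both acidic sites are silylated and the labile silyl ester of 19 is then hydrolysed selectively by aqueous acetic acid, leaving the aryl silyl ether; the phenol must be masked so that the acid can be activated without self-condensation.

Step 13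
Reactants: 17 (1R,4aR,6R,7S,7aR)-6-[(tert-butyldimethylsilyl)oxy]-4-formyl-7-hydroxy-7-(hydroxymethyl)-1,4a,5,6,7,7a-hexahydrocyclopenta[c]pyran-1-yl (3S)-3-methylpentanoate; 20 (2E)-3-[4-(tert-butyldimethylsilyloxy)phenyl]prop-2-enoic acid
Product: 21 [(1R,4aR,6R,7S,7aR)-6-[(tert-butyldimethylsilyl)oxy]-4-formyl-7-hydroxy-1-{[(3S)-3-methylpentanoyl]oxy}-1,4a,5,6,7,7a-hexahydrocyclopenta[c]pyran-7-yl]methyl (2E)-3-[4-(tert-butyldimethylsilyloxy)phenyl]prop-2-enoate
Conditions: 20 (1.2 equiv), EDC·HCl (1.5 equiv), DMAP (0.2 equiv), CH2Cl2, 0 °C to rt
Reagents that add atoms: none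
Why: Steglich-type carbodiimide/DMAP esterification should acylate the primary C10 hydroxyl only, since the tertiary C8 hydroxyl does not compete; the (E)-alkene of the acid is retained.

Step 14
Reactants: 21 [(1R,4aR,6R,7S,7aR)-6-[(tert-butyldimethylsilyl)oxy]-4-formyl-7-hydroxy-1-{[(3S)-3-methylpentanoyl]oxy}-1,4a,5,6,7,7a-hexahydrocyclopenta[c]pyran-7-yl]methyl (2E)-3-[4-(tert-butyldimethylsilyloxy)phenyl]prop-2-enoate
Product: 22 [(1R,4aR,6R,7S,7aR)-4-formyl-6,7-dihydroxy-1-{[(3S)-3-methylpentanoyl]oxy}-1,4a,5,6,7,7a-hexahydrocyclopenta[c]pyran-7-yl]methyl (2E)-3-(4-hydroxyphenyl)prop-2-enoate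
Conditions: HF·pyridine, pyridine, THF, 0 °C to rt
Reagents that add atoms: none
Why: Buffered HF·pyridine should cleave the aryl and the secondary alkyl silyl ether in one operation; at this stage the enol ether is still a vinylogous formate and C1 an acylal-type centre, and both tolerate these mildly acidic conditions.

Step 15
Reactants: 22 [(1R,4aR,6R,7S,7aR)-4-formyl-6,7-dihydroxy-1-{[(3S)-3-methylpentanoyl]oxy}-1,4a,5,6,7,7a-hexahydrocyclopenta[c]pyran-7-yl]methyl (2E)-3-(4-hydroxyphenyl)prop-2-enoate
Product: 23 [(1R,4aR,6R,7S,7aR)-6,7-dihydroxy-4-(hydroxymethyl)-1-{[(3S)-3-methylpentanoyl]oxy}-1,4a,5,6,7,7a-hexahydrocyclopenta[c]pyran-7-yl]methyl (2E)-3-(4-hydroxyphenyl)prop-2-enoate (CNP0241834.3)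
Conditions: NaBH4 (1.2 equiv), CeCl3·7H2O (1.2 equiv), MeOH/THF, −78 °C; acetone, then pH 7 NaH2PO4/Na2HPO4 buffer
Reagents that add atoms: none
Why: Luche reduction: CeCl3-modified NaBH4 at low temperature should reduce the conjugated C11 aldehyde in the 1,2 sense and leave the cinnamate, the C1 ester and the acetal untouched; the acid-labile 4-hydroxymethyl enol ether is formed only here and is worked up at pH 7.

## Compound list

1 | geranyl acetate | CC(C)=CCC/C(C)=C/COC(C)=O | starting material
2 | (2E)-5-(3,3-dimethyloxiran-2-yl)-3-methylpent-2-en-1-yl acetate (racemic epoxide) | CC1(C)OC1CC/C(C)=C/COC(C)=O | intermediate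
3 | (2E)-6,7-dihydroxy-3,7-dimethyloct-2-en-1-yl acetate (glycol, racemic, not isolated) | CC(C)(O)C(O)CC/C(C)=C/COC(C)=O | intermediate
4 | (2E)-3-methyl-6-oxohex-2-en-1-yl acetate | O=CCC/C(C)=C/COC(C)=O | intermediate
5 | dimethyl malonate | COC(=O)CC(=O)OC | starting material
6 | dimethyl 2-[(4E)-6-acetoxy-4-methylhex-4-en-1-ylidene]malonate | COC(=O)C(=CCC/C(C)=C/COC(C)=O)C(=O)OC | intermediate
7 | 2-[(4E)-6-hydroxy-4-methylhex-4-en-1-ylidene]propane-1,3-diol | OCC(CO)=CCC/C(C)=C/CO | intermediate
8 | (6E)-2-formyl-6-methylocta-2,6-dienedial | O=C/C=C(\C)CCC=C(C=O)C=O | intermediate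
9 | (R)-1-[(1E)-7,7-diformyl-3-methylidenehepta-1,6-dien-1-yl]-2-[diphenyl(trimethylsilyloxy)methyl]pyrrolidine (dienamine, not isolated) | C[Si](C)(C)OC(c1ccccc1)(c1ccccc1)[C@H]1CCCN1/C=C/C(=C)CCC=C(C=O)C=O | intermediate
10 | cyclic N,O-aminal: analogue of 11 with the (R)-2-[diphenyl(trimethylsilyloxy)methyl]pyrrolidin-1-yl group at C1 (β) in place of hydroxyl (not isolated) | C[Si](C)(C)OC(c1ccccc1)(c1ccccc1)[C@H]1CCCN1[C@H]1OC=C(C=O)[C@@H]2CCC(=C)[C@H]12 | intermediate
11 | (1S,4aR,7aR)-1-hydroxy-7-methylidene-1,4a,5,6,7,7a-hexahydrocyclopenta[c]pyran-4-carbaldehyde | O[C@H]1OC=C(C=O)[C@@H]2CCC(=C)[C@H]12 | intermediate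
12 | (3S)-3-methylpentanoic acid | CC[C@H](C)CC(=O)O | starting material
13 | (3S)-3-methylpentanoic anhydride | CC[C@H](C)CC(=O)OC(=O)C[C@@H](C)CC | intermediate
14 | (1R,4aR,7aR)-4-formyl-7-methylidene-1,4a,5,6,7,7a-hexahydrocyclopenta[c]pyran-1-yl (3S)-3-methylpentanoate | CC[C@H](C)CC(=O)O[C@H]1OC=C(C=O)[C@@H]2CCC(=C)[C@H]12 | intermediate
15 | (1R,4aR,6R,7aR)-4-formyl-6-hydroxy-7-methylidene-1,4a,5,6,7,7a-hexahydrocyclopenta[c]pyran-1-yl (3S)-3-methylpentanoate | CC[C@H](C)CC(=O)O[C@H]1OC=C(C=O)[C@@H]2C[C@@H](O)C(=C)[C@H]12 | intermediate
16 | (1R,4aR,6R,7aR)-6-[(tert-butyldimethylsilyl)oxy]-4-formyl-7-methylidene-1,4a,5,6,7,7a-hexahydrocyclopenta[c]pyran-1-yl (3S)-3-methylpentanoate | CC[C@H](C)CC(=O)O[C@H]1OC=C(C=O)[C@@H]2C[C@@H](O[Si](C)(C)C(C)(C)C)C(=C)[C@H]12 | intermediate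
17 | (1R,4aR,6R,7S,7aR)-6-[(tert-butyldimethylsilyl)oxy]-4-formyl-7-hydroxy-7-(hydroxymethyl)-1,4a,5,6,7,7a-hexahydrocyclopenta[c]pyran-1-yl (3S)-3-methylpentanoate | CC[C@H](C)CC(=O)O[C@H]1OC=C(C=O)[C@@H]2C[C@@H](O[Si](C)(C)C(C)(C)C)[C@@](O)(CO)[C@H]12 | intermediate
18 | p-coumaric acid, (2E)-3-(4-hydroxyphenyl)prop-2-enoic acid | OC(=O)/C=C/c1ccc(O)cc1 | starting material
19 | tert-butyldimethylsilyl (2E)-3-[4-(tert-butyldimethylsilyloxy)phenyl]prop-2-enoate (not isolated) | CC(C)(C)[Si](C)(C)OC(=O)/C=C/c1ccc(O[Si](C)(C)C(C)(C)C)cc1 | intermediate
20 | (2E)-3-[4-(tert-butyldimethylsilyloxy)phenyl]prop-2-enoic acid | OC(=O)/C=C/c1ccc(O[Si](C)(C)C(C)(C)C)cc1 | intermediate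
21 | [(1R,4aR,6R,7S,7aR)-6-[(tert-butyldimethylsilyl)oxy]-4-formyl-7-hydroxy-1-{[(3S)-3-methylpentanoyl]oxy}-1,4a,5,6,7,7a-hexahydrocyclopenta[c]pyran-7-yl]methyl (2E)-3-[4-(tert-butyldimethylsilyloxy)phenyl]prop-2-enoate | CC[C@H](C)CC(=O)O[C@H]1OC=C(C=O)[C@@H]2C[C@@H](O[Si](C)(C)C(C)(C)C)[C@@](O)(COC(=O)/C=C/c3ccc(O[Si](C)(C)C(C)(C)C)cc3)[C@H]12 | intermediate
22 | [(1R,4aR,6R,7S,7aR)-4-formyl-6,7-dihydroxy-1-{[(3S)-3-methylpentanoyl]oxy}-1,4a,5,6,7,7a-hexahydrocyclopenta[c]pyran-7-yl]methyl (2E)-3-(4-hydroxyphenyl)prop-2-enoate | CC[C@H](C)CC(=O)O[C@H]1OC=C(C=O)[C@@H]2C[C@@H](O)[C@@](O)(COC(=O)/C=C/c3ccc(O)cc3)[C@H]12 | intermediate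
23 | [(1R,4aR,6R,7S,7aR)-6,7-dihydroxy-4-(hydroxymethyl)-1-{[(3S)-3-methylpentanoyl]oxy}-1,4a,5,6,7,7a-hexahydrocyclopenta[c]pyran-7-yl]methyl (2E)-3-(4-hydroxyphenyl)prop-2-enoate | CC[C@H](C)CC(=O)O[C@H]1OC=C(CO)[C@@H]2C[C@@H](O)[C@@](O)(COC(=O)/C=C/c3ccc(O)cc3)[C@H]12 | target

## Step count and least certain steps

Total: 15 steps. Longest linear sequence: 13 steps (steps 1–6, 8–11 and 13–15); steps 7 and 12 prepare the two acyl donors.

**Step 6 (key step, new method).** Three processes are most likely to defeat it. The amine may be captured by the more electrophilic malondialdehyde end, where condensation and loss of a C6 proton would give a stable vinylogous amide while 8 oligomerises. The iminium–enolate pair may lose the C9 proton, or the dienamine may attack through C10; either leads to a conjugated cyclopentene- or cyclopentylidene-carbaldehyde (the usual Rauhut–Currier-type outcome) before O2 can close onto C1, and C9 is lost as a stereocentre. The free lactol may also ring-open and conjugate during handling.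

The fallback gives up the geranyl chain and the dienamine and relies only on enamine activation of a saturated aldehyde. It sets out from dimethyl malonate 5, uses anhydride 13, and returns to the route at 14. Half-saponification of 5 (KOH, MeOH) would give potassium methyl malonate F1. Acylation with pent-4-enoyl chloride (MgCl2, Et3N, MeCN) with loss of CO2 would give methyl 3-oxohept-6-enoate F2. Ketalisation with ethylene glycol (TsOH) would give methyl 2-[2-(but-3-en-1-yl)-1,3-dioxolan-2-yl]acetate F3, and DIBAL-H at −78 °C would give 2-[2-(but-3-en-1-yl)-1,3-dioxolan-2-yl]acetaldehyde F4. Cross-metathesis with crotonaldehyde (second-generation Hoveyda–Grubbs catalyst) would give (2E)-5-[2-(2-oxoethyl)-1,3-dioxolan-2-yl]pent-2-enal F5, a saturated aldehyde tethered to an enal with C8 masked as a ketal. L-Proline in DMSO should then effect the enamine Michael addition and lactolisation, a cyclisation that is established for formyl enals in iridoid synthesis; the hydrogen-bond-directed proline enamine should give the same sense as the (R)-prolinol ether, and the product would be the cis-fused 8,8-ethylenedioxy lactol F6. Acylation with 13 as in step 8 would give its C1 (3S)-3-methylpentanoate F7, mild transketalisation (PdCl2(MeCN)2 in wet acetone, or PPTS) the 8-ketone F8, and non-basic methylenation with Zn, CH2Br2 and TiCl4 the 8(10)-methylene enol ether F9. Vilsmeier–Haack formylation (POCl3, DMF, 0 °C) at C4 of the enol ether would then give 14.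

**Step 11.** Poor facial selectivity is the likely failure. The α face of C8=C10 is the concave face of ring B, next to C1, so the preference for attack anti to the 7β-silyloxy group may be eroded and the 8β-hydroxy epimer formed.

The fallback replaces reagent-face selection by a directed epoxidation and a stereospecific opening. It sets out from 15 and returns at 22. VO(acac)2 and t-BuOOH should epoxidise syn to the free 7β-hydroxyl and give the β-spiro-epoxide F10. Dilute aqueous acid (HClO4, THF/H2O, 0 °C) should open it at the tertiary carbon C8 with inversion, water entering on the α face, to give the 7β,8α,10-triol F11. Esterification of the primary hydroxyl with 20 (EDC·HCl, DMAP, −20 °C) would give the 10-O-[4-(tert-butyldimethylsilyloxy)cinnamoyl] ester F12, and HF·pyridine would give 22.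

**Step 9.** Over-oxidation to the cross-conjugated enone, incomplete preference for the β face at C7, and some ene reaction at C9–H are the likely failures.

The fallback sets C7 by reduction and inversion. It sets out from 14 and returns at 15. Forcing the SeO2 oxidation, or treating the crude alcohol mixture with Dess–Martin periodinane, would give the 7-oxo-8(10)-methylene enone F13. Luche reduction at −78 °C (ketone before the vinylogous formyl group, hydride from the convex β face) should give the 7α-alcohol F14. Mitsunobu inversion with chloroacetic acid (PPh3, DIAD), the nucleophile entering on the convex face, would give the 7β-chloroacetate F15, and thiourea with NaHCO3 in ethanol would remove the chloroacetyl group selectively to give 15.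

**Step 15.** Under the basic borohydride/methoxide conditions the cinnamoyl group may migrate from O10 to the cis 7-hydroxyl or the C1 ester may be methanolysed. The freed allylic enol ether may also solvolyse in the Lewis-acidic methanol.

The fallback reduces before the hydroxyls are freed. It sets out from 21 and returns at 23. Luche reduction of 21 would give the bis-silyl C11 alcohol F16, in which O7 and the phenol are still blocked, and fluoride buffered with acetic acid (TBAF/AcOH, THF, 0 °C) would then remove both silyl groups to give 23.

## Further compounds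

F1 | step 6 | potassium methyl malonate | [K+].[O-]C(=O)CC(=O)OC
F2 | step 6 | methyl 3-oxohept-6-enoate | COC(=O)CC(=O)CCC=C
F3 | step 6 | methyl 2-[2-(but-3-en-1-yl)-1,3-dioxolan-2-yl]acetate | COC(=O)CC1(CCC=C)OCCO1
F4 | step 6 | 2-[2-(but-3-en-1-yl)-1,3-dioxolan-2-yl]acetaldehyde | O=CCC1(CCC=C)OCCO1
F5 | step 6 | (2E)-5-[2-(2-oxoethyl)-1,3-dioxolan-2-yl]pent-2-enal | O=CCC1(CC/C=C/C=O)OCCO1
F6 | step 6 | cis-fused 8,8-ethylenedioxy iridoid lactol without C11 (1β-OH, H5 and H9 β) | O[C@H]1OC=C[C@@H]2CCC3(OCCO3)[C@H]12
F7 | step 6 | C1 (3S)-3-methylpentanoate of F6 | CC[C@H](C)CC(=O)O[C@H]1OC=C[C@@H]2CCC3(OCCO3)[C@H]12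
F8 | step 6 | 8-oxo analogue of F7 (ketal removed) | CC[C@H](C)CC(=O)O[C@H]1OC=C[C@@H]2CCC(=O)[C@H]12
F9 | step 6 | 8(10)-methylene enol ether, 14 without its formyl group | CC[C@H](C)CC(=O)O[C@H]1OC=C[C@@H]2CCC(=C)[C@H]12
F10 | step 11 | 8,10-spiro-epoxide of 15 with the epoxide oxygen β (syn to 7β-OH) | CC[C@H](C)CC(=O)O[C@H]1OC=C(C=O)[C@@H]2C[C@@H](O)[C@]3(CO3)[C@H]12
F11 | step 11 | 7β,8α,10-triol (17 without its silyl group) | CC[C@H](C)CC(=O)O[C@H]1OC=C(C=O)[C@@H]2C[C@@H](O)[C@@](O)(CO)[C@H]12
F12 | step 11 | 10-O-[(2E)-3-(4-tert-butyldimethylsilyloxyphenyl)prop-2-enoyl] ester of F11 (21 with free 7-OH) | CC[C@H](C)CC(=O)O[C@H]1OC=C(C=O)[C@@H]2C[C@@H](O)[C@@](O)(COC(=O)/C=C/c3ccc(O[Si](C)(C)C(C)(C)C)cc3)[C@H]12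
F13 | step 9 | 7-oxo-8(10)-methylene enone derived from 14 | CC[C@H](C)CC(=O)O[C@H]1OC=C(C=O)[C@@H]2CC(=O)C(=C)[C@H]12
F14 | step 9 | 7α-alcohol (C7 epimer of 15) | CC[C@H](C)CC(=O)O[C@H]1OC=C(C=O)[C@@H]2C[C@H](O)C(=C)[C@H]12
F15 | step 9 | 7β-chloroacetate of 15 | CC[C@H](C)CC(=O)O[C@H]1OC=C(C=O)[C@@H]2C[C@@H](OC(=O)CCl)C(=C)[C@H]12
F16 | step 15 | C11 alcohol of 21 (both silyl ethers retained) | CC[C@H](C)CC(=O)O[C@H]1OC=C(CO)[C@@H]2C[C@@H](O[Si](C)(C)C(C)(C)C)[C@@](O)(COC(=O)/C=C/c3ccc(O[Si](C)(C)C(C)(C)C)cc3)[C@H]12
A1 | alternative 1 | cis-bicyclo[3.3.0]octan-3-one precursor with C1 bonded to C3 (1-OTBS, 11-OTBS, 7,10-O-di-tert-butylsilylene, 8-OH) | CC(C)(C)[Si](C)(C)O[C@H]1C(=O)[C@@H](CO[Si](C)(C)C(C)(C)C)[C@@H]2C[C@H]3O[Si](C(C)(C)C)(C(C)(C)C)OC[C@@]3(O)[C@H]12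
A2 | alternative 1 | 3-oxo-3,4-dihydro iridoid lactone acetal | CC(C)(C)[Si](C)(C)O[C@H]1OC(=O)[C@@H](CO[Si](C)(C)C(C)(C)C)[C@@H]2C[C@H]3O[Si](C(C)(C)C)(C(C)(C)C)OC[C@@]3(O)[C@H]12
A3 | alternative 2 | dihydropyran ynal (1-OTBS, methyl ester on C4, 2-oxoethyl on C5, ethynyl on C9) | CC(C)(C)[Si](C)(C)O[C@H]1OC=C(C(=O)OC)[C@H](CC=O)[C@@H]1C#C
A4 | alternative 2 | 7-triethylsilyloxy-8(10)-methylene iridoid ester | CC(C)(C)[Si](C)(C)O[C@H]1OC=C(C(=O)OC)[C@@H]2C[C@@H](O[Si](CC)(CC)CC)C(=C)[C@H]12
A5 | alternative 3 | 10-nor 8-oxo iridoid 7β-O-(iodomethyl)dimethylsilyl ether (1-OTBS, 11-OTBS) | CC(C)(C)[Si](C)(C)O[C@H]1OC=C(CO[Si](C)(C)C(C)(C)C)[C@@H]2C[C@@H](O[Si](C)(C)CI)C(=O)[C@H]12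
A6 | alternative 3 | 7,10-bridged oxasilolane tertiary alcohol | CC(C)(C)[Si](C)(C)O[C@H]1OC=C(CO[Si](C)(C)C(C)(C)C)[C@@H]2C[C@H]3O[Si](C)(C)C[C@@]3(O)[C@H]12
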